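Readings and results are calculated from invented constants; noise was put on by code.

Over 2.5 d the flask runs 12.0 times as long as the part followed so far, and the last reading of that part still shows 8.7% starting material beside 11.2% target.

- eta: starting material 0.82 M; gas phase 73 mM (held); protic impurity 0.246 M; the very flask that is asked about, followed so far
- flask: starting material 0.82 M; gas phase 73 mM (held); protic impurity 0.246 M; time 2.5 d

eta run (percent of the starting material charged)

| time / h | target / % | starting material / % |
|---|---|---|
| 0.667 | 2.5 | 78.9 |
| 1.33 | 4.4 | 58.9 |
| 2.00 | 6.5 | 46.7 |
| 3.00 | 9.8 | 29.2 |
| 4.00 | 9.6 | 17.9 |
| 5.00 | 11.2 | 8.7 |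

(readings scatter by 1 percentage point)

- how much target there is at 2.5 d, in percent of the starting material charged
- concentration of dissolved gas in solution at 2.5 d, in percent of saturation

- at the start none of the gas phase is in solution

Two extreme versions of this flask can be solved in the head. In the poor one, the remaining starting material gives no target and the yield stays at 11.2%; in the rich one, all of it becomes target, which gives 19.9%. Pooled over the readings of the eta run, target found per starting material consumed, the selectivity, reads 12.2%, far below one, and no reading shows target falling by more than the scatter of 1 percentage point. So the flask should lie near the poor end. Replacing the curve by this mean, the remainder adds 1.1 points, and this reckoning gives 12.3%. A tail at twice that ratio adds the same again, about the scatter of a reading.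

The forecast also gives 12.3% target, on the ground that “Target tracks starting material consumed at a steady ratio”, and 99% of saturation for the dissolved gas.

The flask gives 14.8% target and dissolved gas at >99.9% of saturation, and the forecast stands within the tolerance on both.

    gas phase ⇌ dissolved gas, rate k1*(csat - [dissolved gas]) (kL = 2.60 × 10⁻⁴ s⁻¹)
    starting material + dissolved gas → target (k = 0.00250 M⁻¹ s⁻¹)
    starting material → side product A (k = 7.90 × 10⁻⁵ s⁻¹)
    target ⇌ isomer of the product (K = 0.650, k = 2.50 × 10⁻⁴ s⁻¹)
    dissolved gas + protic impurity → quenched reagent (k = 5.60 × 10⁻⁴ M⁻¹ s⁻¹)
    starting material + target → side product B (k = 1.20 × 10⁻⁴ M⁻¹ s⁻¹)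

With 0% starting material left, the ratio of this flask equals its yield, 14.8%, which stands 2.6 points above the 12.2% read from the eta run and inside the band from 11.2% to 19.9%. The neighbouring flask is charged with 0.33 M starting material, and it too ends with 0% left, so its yield is again its ratio. Its target is 22.2% of its charge, 1.82 times the ratio read from the eta run.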